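Decide, before this flask is left until 20 h, whether that time will do or a longer stay must be planned.

the same everywhere: electrophile 14 mM
- north-east: free base 21 mM (fed, over 80 min); protonated nucleophile 42 mM; the very flask that is asked about, followed so far
- flask: free base 21.0 mM (fed, over 80 min); protonated nucleophile 42.0 mM; time 20 h

- north-east (time / h: electrophile / %, product / %): 0.333: 95, 3; 0.500: 91, 2; 0.833: 91, 4; 1.33: 83, 4; 2.50: 68, 11; 4.00: 53, 19

(standard deviation of a reading: 1.5 percentage points)

- what has gone from electrophile into another species counts as reacted, even if it can come back
- the earlier runs do not show how much of nucleophile is bound; that part of a forecast is a guess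

- part of the electrophile that has reacted at 20 h
- share of the unused nucleophile that is free and not bound as protonated nucleophile, at 20 h

You can read the decision off the north-east run, which is this same flask followed so far. Start at the end of the feed, 1.33 h, and go to the last reading, 4.00 h. Product made per hour, divided by the mean electrophile present, gives 0.0826 h⁻¹. Call this the drain constant, a pseudo-first-order constant and a reading that carries the scatter of 1.5 percentage points.

Now join that to the other end. At 4.00 h the part of the charge that is not yet product reads 81.0 %, and electrophile is a fraction 0.654 of that. If that fraction holds, the unfinished material drains at 0.0541 h⁻¹. In the north-east flask electrophile then stands at 22.3 % at 20 h, so I reckon 77.7 % reacted. I would keep the charge and plan a longer stay if the electrophile is to be used up. The readings do not show the binding of nucleophile, so I give no number for it.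

The forecast, noting that “any reversibility would leave a little more”, gives 88 % reacted, higher than my figure, and guesses 25 % free.

The flask gives 79.7 % reacted and 0.383 % free.

    electrophile + nucleophile → acid set free + product (k = 0.160 L mol⁻¹ s⁻¹)
    nucleophile + acid set free ⇌ protonated nucleophile, settled at all times (K = 1.00 × 10⁶ L mol⁻¹)
    acid set free + free base ⇌ salt of the base (K = 1.50 × 10⁵ L mol⁻¹, k = 0.0550 L mol⁻¹ s⁻¹)
    acid set free → by-product carried off (k = 8.50 × 10⁻⁵ s⁻¹)
    electrophile ⇌ dormant form (K = 0.860, k = 3.30 × 10⁻⁵ s⁻¹)

In this flask at 6.73 h electrophile went to product at 0.64 of its forward rate into the dormant form, and at 20 h the dormant form holds 23.2 % beside 20.3 % of electrophile. The drain constant, read as 0.0826 h⁻¹ from the north-east readings, is by the product step 0.16 L mol⁻¹ s⁻¹ times c(nucleophile), which gives 0.0755 h⁻¹ in this flask with 0.131 mM of nucleophile at 20.0 h, but less, 0.0430 h⁻¹, with 0.0746 mM at that time in a neighbour flask charged with 17 mM of protonated nucleophile, where 29.6 % of the electrophile is left.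

The readings are calculated for substances that don't exist, and the scatter is random.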